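**Plan**

- Cuts, target to fragments: C3–C(aroyl) and the O-protecting groups; C5–C6 of ring B (key step); C5–C9 and C2–OMe (ring A); C3–C4 (acetylide acylation); C1–C8 ([3,3] shift); then C1–prenyl, C5–geranyl, C7–geranyl and C7=C8 (three alkylations, one olefination).
- Forward: the allylic alcohol C6H2(OH)–C7(geranyl)=C8Me2 is esterified with prenylated (R)-3-hydroxybutanoate and an ester-enolate Claisen shift joins C1 to C8. The acid/carbinol pair becomes the C9 ester and the C2 alkyne, acylation gives the ynone, and methoxide addition/Dieckmann closure gives ring A first.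
- Feature used: in the ring-A trione C2-methyl enol ether, C5 is the only C–H between the C4 and C9 carbonyls, and C6 is the terminal methylene of the C8Me2–C7(=C6H2)–geranyl chain on C1. A C5 radical therefore reaches C6 through the six-membered array C5–C9–C1–C8–C7–C6, ring B closes second, and C7 is set by hydrogen delivery.
- End: C3 lithiation/aroylation and one global deprotection.
- Stereochemistry: C1 comes from the (R)-carbinol of methyl (R)-3-hydroxybutanoate through the chelated enolate of the Claisen step (the carbinol is then oxidised away). C5 is dictated by the one-carbon C9 bridge, C7 by exo-face hydrogen transfer, and the E-alkenes are bought with geranyl bromide.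

Key step: step 13

Remark: core atoms are numbered as in bicyclo[3.3.1]nonane — C1 (prenyl bridgehead), C2–C3–C4 (C3 aroyl), C5 (geranyl bridgehead), C6, C7 (geranyl), C8 (CMe2), C9 (bridging C=O) — and open-chain precursors carry the same labels; the target is written as its C2-keto/C4-enol tautomer.

Remark: lithiated or sodiated species generated and consumed inside one step are not numbered; covalent intermediates of telescoped steps are.

**Route**

Step 1
Reactants: 1 geranyl bromide; 2 triethyl phosphonoacetate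
Product: 3 ethyl (4E)-2-(diethoxyphosphoryl)-5,9-dimethyldeca-4,8-dienoate (racemic)
Conditions: NaH, THF, 0 °C; then 1, rt
Reagents that add atoms: none
Why: SN2 C-alkylation of the sodium phosphonoacetate anion by the allylic bromide puts the geranyl chain on the future C7 without touching the E-alkene, and the new stereocentre is destroyed in step 2.

Step 2
Reactants: 3 ethyl (4E)-2-(diethoxyphosphoryl)-5,9-dimethyldeca-4,8-dienoate
Product: 4 ethyl (4E)-5,9-dimethyl-2-(propan-2-ylidene)deca-4,8-dienoate
Conditions: NaH, DME, 0 °C; acetone (excess), reflux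
Reagents that add atoms: acetone, CC(C)=O
Why: Horner–Wadsworth–Emmons olefination of the symmetrical ketone gives the tetrasubstituted enoate with no E/Z question and creates the C7=C8 unit carrying both C8 methyl groups.

Step 3
Reactants: 4 ethyl (4E)-5,9-dimethyl-2-(propan-2-ylidene)deca-4,8-dienoate
Product: 5 (4E)-5,9-dimethyl-2-(propan-2-ylidene)deca-4,8-dien-1-ol
Conditions: DIBAL-H (2.3 equiv), CH2Cl2, −78 °C; Rochelle salt
Reagents that add atoms: none
Why: 1,2-reduction of the enoate by DIBAL-H gives the primary allylic alcohol (C6–OH) and leaves the isolated alkenes alone.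

Step 4
Reactants: 6 methyl (R)-3-hydroxybutanoate; 7 prenyl bromide
Product: 8 methyl (2R,3R)-3-hydroxy-2-(3-methylbut-2-en-1-yl)butanoate
Conditions: LDA (2.2 equiv), THF, −78 → −20 °C; 7, DMPU, −78 → 0 °C; H2O
Reagents that add atoms: none
Why: Fráter–Seebach alkylation of the chelated lithium dianion introduces prenyl anti to the carbinol methyl, and only the (R)-carbinol centre matters later because the α-centre is enolised again in step 6.

Step 5
Reactants: 8 methyl (2R,3R)-3-hydroxy-2-(3-methylbut-2-en-1-yl)butanoate; 5 (4E)-5,9-dimethyl-2-(propan-2-ylidene)deca-4,8-dien-1-ol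
Product: 9 [(4E)-5,9-dimethyl-2-(propan-2-ylidene)deca-4,8-dien-1-yl] (2R,3R)-3-hydroxy-2-(3-methylbut-2-en-1-yl)butanoate
Conditions: 1-hydroxy-3-isothiocyanato-1,1,3,3-tetrabutyldistannoxane (5 mol%), toluene, reflux, removal of MeOH
Reagents that add atoms: none
Why: tin-catalysed transesterification under neutral conditions, driven by loss of methanol, joins the fragments as the allyl ester without dehydration or retro-aldol cleavage of the β-hydroxy ester.

Step 6
Reactants: 9 [(4E)-5,9-dimethyl-2-(propan-2-ylidene)deca-4,8-dien-1-yl] (2R,3R)-3-hydroxy-2-(3-methylbut-2-en-1-yl)butanoate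
Product: 10 (2R,6E)-2-[(1R)-1-hydroxyethyl]-3,3,7,11-tetramethyl-4-methylidene-2-(3-methylbut-2-en-1-yl)dodeca-6,10-dienoic acid
Conditions: LDA (2.3 equiv), THF, −78 → 45 °C; then 1 M HCl
Reagents that add atoms: none
Why: double deprotonation gives the lithium-chelated ester enolate/alkoxide, whose ester-enolate (Ireland-type) Claisen rearrangement forms C1–C8 on the enolate face anti to the carbinol methyl (the sense of Fráter–Seebach alkylations), so the (R)-carbinol sets the quaternary C1, and the minor diastereomer is removed by chromatography.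

Step 7
Reactants: 10 (2R,6E)-2-[(1R)-1-hydroxyethyl]-3,3,7,11-tetramethyl-4-methylidene-2-(3-methylbut-2-en-1-yl)dodeca-6,10-dienoic acid
Product: 11 methyl (2R,6E)-2-[(1R)-1-hydroxyethyl]-3,3,7,11-tetramethyl-4-methylidene-2-(3-methylbut-2-en-1-yl)dodeca-6,10-dienoate
Conditions: TMSCHN2, toluene/MeOH 4:1, 0 °C
Reagents that add atoms: (trimethylsilyl)diazomethane, C[Si](C)(C)C=[N+]=[N-]
Why: esterification with TMS-diazomethane alkylates the carboxylate oxygen, so the congestion around the C9 carboxyl carbon does not matter.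

Step 8
Reactants: 11 methyl (2R,6E)-2-[(1R)-1-hydroxyethyl]-3,3,7,11-tetramethyl-4-methylidene-2-(3-methylbut-2-en-1-yl)dodeca-6,10-dienoate
Product: 12 methyl (2R,6E)-2-acetyl-3,3,7,11-tetramethyl-4-methylidene-2-(3-methylbut-2-en-1-yl)dodeca-6,10-dienoate
Conditions: Dess–Martin periodinane, pyridine, CH2Cl2, 0 °C → rt
Reagents that add atoms: none
Why: Dess–Martin oxidation turns the carbinol into the C2 methyl ketone under near-neutral conditions, the quaternary C1 cannot epimerise, and the relay stereocentre is erased as planned.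

Step 9
Reactants: 12 methyl (2R,6E)-2-acetyl-3,3,7,11-tetramethyl-4-methylidene-2-(3-methylbut-2-en-1-yl)dodeca-6,10-dienoate
Product: 14 methyl (2S,6E)-2-ethynyl-3,3,7,11-tetramethyl-4-methylidene-2-(3-methylbut-2-en-1-yl)dodeca-6,10-dienoate, via enol phosphate 13 (not isolated)
Conditions: LDA (1.1 equiv), THF, −78 °C; ClP(O)(OEt)2, → rt; LDA (2.4 equiv), −78 °C → rt; H2O
Reagents that add atoms: none
Why: the acetyl methyl is the only enolisable position, its enolate is O-phosphorylated and the enol phosphate eliminates with excess LDA to the terminal alkyne (ketone-to-alkyne conversion via an enol phosphate), while the ester has no α-hydrogen and is too hindered to be attacked.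

Step 10
Reactants: 15 N-methoxy-N-methylacetamide; 1 geranyl bromide
Product: 16 (4E)-N-methoxy-N,5,9-trimethyldeca-4,8-dienamide
Conditions: LDA, THF, −78 °C; 1, −78 → −20 °C
Reagents that add atoms: none
Why: SN2 alkylation of the lithium enolate of the Weinreb acetamide by the allylic bromide gives the C4–C5 unit already carrying the C5 geranyl chain.

Step 11
Reactants: 14 methyl (2S,6E)-2-ethynyl-3,3,7,11-tetramethyl-4-methylidene-2-(3-methylbut-2-en-1-yl)dodeca-6,10-dienoate; 16 (4E)-N-methoxy-N,5,9-trimethyldeca-4,8-dienamide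
Product: 17 methyl (2S,6E)-2-[(6E)-7,11-dimethyl-3-oxododeca-6,10-dien-1-yn-1-yl]-3,3,7,11-tetramethyl-4-methylidene-2-(3-methylbut-2-en-1-yl)dodeca-6,10-dienoate
Conditions: n-BuLi (1.05 equiv), THF, −78 °C; 16, −78 → 0 °C; cold 1 M HCl
Reagents that add atoms: none
Why: the lithium acetylide adds once to the Weinreb amide through the chelated tetrahedral intermediate and gives the ynone C2≡C3–C4(=O) on work-up, the hindered methyl ester being spared at low temperature.

Step 12
Reactants: 17 methyl (2S,6E)-2-[(6E)-7,11-dimethyl-3-oxododeca-6,10-dien-1-yn-1-yl]-3,3,7,11-tetramethyl-4-methylidene-2-(3-methylbut-2-en-1-yl)dodeca-6,10-dienoate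
Product: 19 (6R)-2-[(2E)-3,7-dimethylocta-2,6-dien-1-yl]-5-methoxy-6-(3-methylbut-2-en-1-yl)-6-[(5E)-2,6,10-trimethyl-3-methylideneundeca-5,9-dien-2-yl]cyclohex-4-ene-1,3-dione (ring-A trione C2-methyl enol ether; C5 epimers and enol), via β-methoxy enone 18 (not isolated)
Conditions: NaOMe (2.5 equiv), MeOH, 0 → 60 °C; then AcOH
Reagents that add atoms: methanol, CO
Why: methoxide adds to the ynone at C2 (oxa-Michael addition), the enol-ether geometries equilibrate by reversible methoxide addition, and the C5 enolate of the isomer with C1 cis to C4 closes ring A onto the C9 methyl ester (Dieckmann condensation), the acidic product enolate making closure irreversible and methoxide/methanol making every exchange degenerate.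

Step 13
Reactants: 19 ring-A trione C2-methyl enol ether (C5 epimers)
Product: 20 (1R,5S,7S)-5,7-bis[(2E)-3,7-dimethylocta-2,6-dien-1-yl]-2-methoxy-8,8-dimethyl-1-(3-methylbut-2-en-1-yl)bicyclo[3.3.1]non-2-ene-4,9-dione (7-geranyl endo, syn to C2–C4)
Conditions: RVC anode, Pt cathode, undivided cell, constant current (ca. 2.2 F/mol), Cp2Fe (10 mol%), t-BuSH (10 equiv), 1,4-cyclohexadiene (5 equiv), NaOMe (0.2 equiv), n-Bu4NBF4, THF/MeOH 4:1, 25 °C
Reagents that add atoms: none
Why: Proposed new method: methoxide formed at the cathode deprotonates C5 (the only acidic C–H, because the C2 enol ether makes C3 a vinyl CH), anodically regenerated ferrocenium oxidises this enolate to the radical flanked by C4=O and C9=O, the radical adds to the terminal C6 of the C6=C7 alkene, and the tertiary C7 radical takes a hydrogen atom from t-BuSH, whose thiyl radical is repaired by 1,4-cyclohexadiene while the cyclohexadienyl radical is oxidised to benzene and protons are reduced to H2. The closest known reactions are ferrocene-mediated anodic oxidations of 1,3-dicarbonyl and amide anions followed by radical cyclisation with hydrogen transfer from 1,4-cyclohexadiene, Mn(III) oxidative cyclisations of dicarbonyls onto alkenes, and thiol-mediated radical hydroalkylation. Ring B closes 6-endo-trig through C5–C6, favoured because C6 is an unsubstituted terminus that leaves a tertiary radical and because the C9 carbonyl lies inside the forming ring, which disfavours 5-exo attack at C7 or on the C1 prenyl group. C5 is controlled by the bridge, since the chain on C1 can bond only on the ring-A face it occupies and the planar radical from both C5 epimers of 19 gives one bridgehead; C7 is controlled by approach of the bulky thiol to the convex exo face, which leaves the geranyl chain endo. The step needs oxidation of the enolate in the presence of five isolated alkenes (secured by the low potential of the mediator) and hydrogen transfer that outruns reversible 3-exo closure of the homoallylic C7 radical (high thiol concentration), with cyclohexadiene keeping thiyl radicals too short-lived to isomerise the E-alkenes. The product has no C5–H and cannot be oxidised again.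

Step 14
Reactants: 21 3,4-dihydroxybenzoic acid
Product: 23 3,4-bis(tert-butyldimethylsilyloxy)benzoic acid, via tris-silyl ester 22 (not isolated)
Conditions: TBSCl (3.3 equiv), imidazole, DMF, rt; then AcOH/H2O/THF, rt
Reagents that add atoms: tert-butyldimethylsilyl chloride, CC(C)(C)[Si](C)(C)Cl
Why: exhaustive silylation followed by selective hydrolysis of the labile silyl ester under mild aqueous acid leaves the two aryl silyl ethers in place.

Step 15
Reactants: 23 3,4-bis(tert-butyldimethylsilyloxy)benzoic acid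
Product: 24 3,4-bis(tert-butyldimethylsilyloxy)benzoyl chloride
Conditions: (COCl)2, DMF (cat.), CH2Cl2, 0 °C → rt
Reagents that add atoms: oxalyl chloride, O=C(Cl)C(=O)Cl
Why: Vilsmeier-type activation with oxalyl chloride and catalytic DMF converts the acid into the acid chloride under conditions the aryl silyl ethers tolerate.

Step 16
Reactants: 20 des-aroyl core C2-methyl enol ether; 24 3,4-bis(tert-butyldimethylsilyloxy)benzoyl chloride
Product: 25 3-[3,4-bis(tert-butyldimethylsilyloxy)benzoyl] derivative of 20 (same configuration at C1, C5 and C7)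
Conditions: LiTMP (1.3 equiv), THF, −78 °C; 24, −78 → −40 °C
Reagents that add atoms: none
Why: LiTMP removes the C3 vinyl proton of the vinylogous ester (the only acidic C–H left, both ketones being flanked by quaternary carbons) and the vinyllithium is C-acylated by the aroyl chloride.

Step 17
Reactants: 25 3-aroyl bis-silyl methyl enol ether
Product: 26 oblongifolin D
Conditions: LiOH·H2O (10 equiv), 1,4-dioxane/H2O 4:1, 90 °C, Ar; then 1 M HCl
Reagents that add atoms: lithium hydroxide, [Li+].[OH-]
Why: hydroxide cleaves both aryl silyl ethers and hydrolyses the vinylogous methyl ester by addition–elimination at C2, giving the enolised β-triketone, whose delocalised anion resists retro-Claisen cleavage until acidification and leaves all three stereocentres untouched.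

**Compound list**

1 | geranyl bromide | CC(C)=CCC/C(C)=C/CBr | starting material
2 | triethyl phosphonoacetate | CCOC(=O)CP(=O)(OCC)OCC | starting material
3 | ethyl (4E)-2-(diethoxyphosphoryl)-5,9-dimethyldeca-4,8-dienoate (racemic) | CCOC(=O)C(C/C=C(\C)CCC=C(C)C)P(=O)(OCC)OCC | intermediate
4 | ethyl (4E)-5,9-dimethyl-2-(propan-2-ylidene)deca-4,8-dienoate | CCOC(=O)C(C/C=C(\C)CCC=C(C)C)=C(C)C | intermediate
5 | (4E)-5,9-dimethyl-2-(propan-2-ylidene)deca-4,8-dien-1-ol | OCC(C/C=C(\C)CCC=C(C)C)=C(C)C | intermediate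
6 | methyl (R)-3-hydroxybutanoate | C[C@@H](O)CC(=O)OC | starting material
7 | prenyl bromide (1-bromo-3-methylbut-2-ene) | CC(C)=CCBr | starting material
8 | methyl (2R,3R)-3-hydroxy-2-(3-methylbut-2-en-1-yl)butanoate | C[C@@H](O)[C@@H](CC=C(C)C)C(=O)OC | intermediate
9 | [(4E)-5,9-dimethyl-2-(propan-2-ylidene)deca-4,8-dien-1-yl] (2R,3R)-3-hydroxy-2-(3-methylbut-2-en-1-yl)butanoate | C[C@@H](O)[C@@H](CC=C(C)C)C(=O)OCC(C/C=C(\C)CCC=C(C)C)=C(C)C | intermediate
10 | (2R,6E)-2-[(1R)-1-hydroxyethyl]-3,3,7,11-tetramethyl-4-methylidene-2-(3-methylbut-2-en-1-yl)dodeca-6,10-dienoic acid | C[C@@H](O)[C@](CC=C(C)C)(C(=O)O)C(C)(C)C(=C)C/C=C(\C)CCC=C(C)C | intermediate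
11 | methyl (2R,6E)-2-[(1R)-1-hydroxyethyl]-3,3,7,11-tetramethyl-4-methylidene-2-(3-methylbut-2-en-1-yl)dodeca-6,10-dienoate | C[C@@H](O)[C@](CC=C(C)C)(C(=O)OC)C(C)(C)C(=C)C/C=C(\C)CCC=C(C)C | intermediate
12 | methyl (2R,6E)-2-acetyl-3,3,7,11-tetramethyl-4-methylidene-2-(3-methylbut-2-en-1-yl)dodeca-6,10-dienoate | CC(=O)[C@](CC=C(C)C)(C(=O)OC)C(C)(C)C(=C)C/C=C(\C)CCC=C(C)C | intermediate
13 | methyl (2R,6E)-2-{1-[(diethoxyphosphoryl)oxy]ethenyl}-3,3,7,11-tetramethyl-4-methylidene-2-(3-methylbut-2-en-1-yl)dodeca-6,10-dienoate (enol phosphate) | C=C(OP(=O)(OCC)OCC)[C@](CC=C(C)C)(C(=O)OC)C(C)(C)C(=C)C/C=C(\C)CCC=C(C)C | intermediate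
14 | methyl (2S,6E)-2-ethynyl-3,3,7,11-tetramethyl-4-methylidene-2-(3-methylbut-2-en-1-yl)dodeca-6,10-dienoate | C#C[C@](CC=C(C)C)(C(=O)OC)C(C)(C)C(=C)C/C=C(\C)CCC=C(C)C | intermediate
15 | N-methoxy-N-methylacetamide | CC(=O)N(C)OC | starting material
16 | (4E)-N-methoxy-N,5,9-trimethyldeca-4,8-dienamide | CON(C)C(=O)CC/C=C(\C)CCC=C(C)C | intermediate
17 | methyl (2S,6E)-2-[(6E)-7,11-dimethyl-3-oxododeca-6,10-dien-1-yn-1-yl]-3,3,7,11-tetramethyl-4-methylidene-2-(3-methylbut-2-en-1-yl)dodeca-6,10-dienoate (ynone) | CC(C)=CCC/C(C)=C/CCC(=O)C#C[C@](CC=C(C)C)(C(=O)OC)C(C)(C)C(=C)C/C=C(\C)CCC=C(C)C | intermediate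
18 | methyl (2R,6E)-2-[(6E)-1-methoxy-7,11-dimethyl-3-oxododeca-1,6,10-trien-1-yl]-3,3,7,11-tetramethyl-4-methylidene-2-(3-methylbut-2-en-1-yl)dodeca-6,10-dienoate (β-methoxy enone, both enol-ether geometries) | CC(C)=CCC/C(C)=C/CCC(=O)C=C(OC)[C@](CC=C(C)C)(C(=O)OC)C(C)(C)C(=C)C/C=C(\C)CCC=C(C)C | intermediate
19 | (6R)-2-[(2E)-3,7-dimethylocta-2,6-dien-1-yl]-5-methoxy-6-(3-methylbut-2-en-1-yl)-6-[(5E)-2,6,10-trimethyl-3-methylideneundeca-5,9-dien-2-yl]cyclohex-4-ene-1,3-dione (C5 epimers; C1 R in core numbering) | C=C(C/C=C(\C)CCC=C(C)C)C(C)(C)[C@]1(CC=C(C)C)C(OC)=CC(=O)C(C/C=C(\C)CCC=C(C)C)C1=O | intermediate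
20 | (1R,5S,7S)-5,7-bis[(2E)-3,7-dimethylocta-2,6-dien-1-yl]-2-methoxy-8,8-dimethyl-1-(3-methylbut-2-en-1-yl)bicyclo[3.3.1]non-2-ene-4,9-dione (7-geranyl endo) | CC(C)=CCC/C(C)=C/C[C@H]1C[C@]2(C/C=C(\C)CCC=C(C)C)C(=O)[C@@](CC=C(C)C)(C(OC)=CC2=O)C1(C)C | intermediate
21 | 3,4-dihydroxybenzoic acid | OC(=O)c1ccc(O)c(O)c1 | starting material
22 | tert-butyldimethylsilyl 3,4-bis(tert-butyldimethylsilyloxy)benzoate | CC(C)(C)[Si](C)(C)OC(=O)c1ccc(O[Si](C)(C)C(C)(C)C)c(O[Si](C)(C)C(C)(C)C)c1 | intermediate
23 | 3,4-bis(tert-butyldimethylsilyloxy)benzoic acid | CC(C)(C)[Si](C)(C)Oc1ccc(C(=O)O)cc1O[Si](C)(C)C(C)(C)C | intermediate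
24 | 3,4-bis(tert-butyldimethylsilyloxy)benzoyl chloride | CC(C)(C)[Si](C)(C)Oc1ccc(C(=O)Cl)cc1O[Si](C)(C)C(C)(C)C | intermediate
25 | 3-[3,4-bis(tert-butyldimethylsilyloxy)benzoyl]-5,7-digeranyl-2-methoxy-8,8-dimethyl-1-prenylbicyclo[3.3.1]non-2-ene-4,9-dione (C1, C5, C7 as in 20; 7-geranyl endo) | CC(C)=CCC/C(C)=C/C[C@H]1C[C@]2(C/C=C(\C)CCC=C(C)C)C(=O)[C@@](CC=C(C)C)(C(OC)=C(C(=O)c3ccc(O[Si](C)(C)C(C)(C)C)c(O[Si](C)(C)C(C)(C)C)c3)C2=O)C1(C)C | intermediate
26 | oblongifolin D | CC(C)=CCC/C(C)=C/C[C@H]1C[C@]2(C/C=C(\C)CCC=C(C)C)C(=O)[C@@](CC=C(C)C)(C(=O)C(C(=O)c3ccc(O)c(O)c3)=C2O)C1(C)C | target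

**Count and risks**

Total steps: 17. Longest linear sequence: 13 (steps 1–3, 5–9, 11–13, 16, 17).

Steps most likely to fail:

1. Step 13 (proposed new method). The C5 radical may be handed a hydrogen atom before it cyclises (returning 19), may close 5-exo onto the prenyl group, or the C7 radical may be reduced on the endo face or scramble its neighbouring alkene; residual thiyl radicals may also isomerise E-alkenes. Fallback with known chemistry, setting out from 19: bromination at C5 with N-bromosuccinimide (CH2Cl2, 0 °C) should give the 5-bromo trione enol ether F1. Slow addition of Bu3SnH with AIBN and catalytic diphenyl diselenide (benzeneselenol as the fast hydrogen donor) in benzene at 80 °C generates the same C5 radical by bromine abstraction; it cyclises 6-endo onto C6 and is reduced at C7 from the exo face (tin hydride cyclisation of a 2-halo-1,3-dicarbonyl). The sequence comes back at 20.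

2. Step 6. The congested [3,3] shift between two fully substituted termini may stall, the dianion may fragment to a ketene and alkoxide or undergo retro-aldol cleavage on warming, or the facial preference may be weak. Fallback, setting out from 5 and 7: alkylation of methyl acetoacetate with 7 (K2CO3, acetone) gives methyl 2-prenylacetoacetate F2. Mitsunobu O-alkylation with 5 (PPh3, DIAD, toluene) gives the allyl enol ether F3, either geometry being usable. Heating (xylene, 140 °C) effects the neutral Claisen rearrangement to the racemic keto ester F4. Corey–Bakshi–Shibata reduction ((S)-Me-CBS, catecholborane, toluene, −40 °C) then converts both enantiomers into (R)-carbinols, that is 11 and its C2-epimer F5, which are diastereomers and are separated by chromatography. The sequence comes back at 11, before step 8.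

3. Step 12. The C9 ester, flanked by two quaternary carbons, may resist intramolecular acylation so that the sequence stops at 18, or methoxide may cleave the ynone. Fallback replacing ester acylation by aldol addition and oxidation, setting out from 14: excess DIBAL-H (CH2Cl2, −78 → 0 °C) reduces the ester to the alkynyl alcohol F6. Double deprotonation (n-BuLi, 2.1 equiv) and acylation with 16 gives the hydroxy ynone F7, and Dess–Martin oxidation the ynone aldehyde F8. K2CO3 in methanol at 0 °C adds methanol to the ynone (β-methoxy enone aldehyde F9), and the C5 enolate closes ring A by aldol addition to the unhindered aldehyde, giving the aldol F10. A second Dess–Martin oxidation returns the route to 19.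

Further compounds

F1 | step 13 | (6R)-2-bromo-2-geranyl-5-methoxy-6-prenyl-6-[(5E)-2,6,10-trimethyl-3-methylideneundeca-5,9-dien-2-yl]cyclohex-4-ene-1,3-dione (C5-bromo derivative of 19, both C5 epimers) | C=C(C/C=C(\C)CCC=C(C)C)C(C)(C)[C@]1(CC=C(C)C)C(OC)=CC(=O)C(Br)(C/C=C(\C)CCC=C(C)C)C1=O
F2 | step 6 | methyl 2-(3-methylbut-2-en-1-yl)-3-oxobutanoate (racemic) | CC(=O)C(CC=C(C)C)C(=O)OC
F3 | step 6 | methyl 3-{[(4E)-5,9-dimethyl-2-(propan-2-ylidene)deca-4,8-dien-1-yl]oxy}-2-(3-methylbut-2-en-1-yl)but-2-enoate (enol-ether E/Z mixture) | CC(OCC(C/C=C(\C)CCC=C(C)C)=C(C)C)=C(CC=C(C)C)C(=O)OC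
F4 | step 6 | methyl (6E)-2-acetyl-3,3,7,11-tetramethyl-4-methylidene-2-(3-methylbut-2-en-1-yl)dodeca-6,10-dienoate (racemic 12) | CC(=O)C(CC=C(C)C)(C(=O)OC)C(C)(C)C(=C)C/C=C(\C)CCC=C(C)C
F5 | step 6 | methyl (2S,6E)-2-[(1R)-1-hydroxyethyl]-3,3,7,11-tetramethyl-4-methylidene-2-(3-methylbut-2-en-1-yl)dodeca-6,10-dienoate (C2-epimer of 11, discarded) | C[C@@H](O)[C@@](CC=C(C)C)(C(=O)OC)C(C)(C)C(=C)C/C=C(\C)CCC=C(C)C
F6 | step 12 | (2S,6E)-2-ethynyl-3,3,7,11-tetramethyl-4-methylidene-2-(3-methylbut-2-en-1-yl)dodeca-6,10-dien-1-ol | C#C[C@](CC=C(C)C)(CO)C(C)(C)C(=C)C/C=C(\C)CCC=C(C)C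
F7 | step 12 | hydroxy ynone: the C9 primary alcohol corresponding to 17 | CC(C)=CCC/C(C)=C/CCC(=O)C#C[C@](CC=C(C)C)(CO)C(C)(C)C(=C)C/C=C(\C)CCC=C(C)C
F8 | step 12 | ynone aldehyde: the C9 aldehyde corresponding to 17 | CC(C)=CCC/C(C)=C/CCC(=O)C#C[C@](CC=C(C)C)(C=O)C(C)(C)C(=C)C/C=C(\C)CCC=C(C)C
F9 | step 12 | β-methoxy enone aldehyde: the C9 aldehyde corresponding to 18 | CC(C)=CCC/C(C)=C/CCC(=O)C=C(OC)[C@](CC=C(C)C)(C=O)C(C)(C)C(=C)C/C=C(\C)CCC=C(C)C
F10 | step 12 | aldol: 19 with C9 as secondary alcohol (C5 and C9 diastereomers) | C=C(C/C=C(\C)CCC=C(C)C)C(C)(C)[C@]1(CC=C(C)C)C(OC)=CC(=O)C(C/C=C(\C)CCC=C(C)C)C1O
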